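A slow catalyst round is what you are counting in these flasks, so here is the chemistry and what is asked of it.

    substrate + free catalyst ⇌ catalyst intermediate A (K1 = 51 M⁻¹, k1 = 0.0598 M⁻¹ s⁻¹)
    coupling partner + catalyst intermediate A → catalyst intermediate B (k2 = 0.0392 M⁻¹ s⁻¹)
    catalyst intermediate B → by-product + catalyst intermediate C (k3 = 0.00154 s⁻¹)
    catalyst intermediate C → free catalyst + product (k4 = 0.00420 s⁻¹)
    free catalyst → spent catalyst (k5 = 3.88 × 10⁻⁸ s⁻¹)

in all of them: free catalyst 2.9 mol%

| run | substrate | coupling partner | time | remark |
|---|---|---|---|---|
| south-east | 0.059 M (fed, over 6.40 h) | 1.50 equiv | 8.0 h | all but substrate at the start; substrate goes in evenly over 6.40 h, the run ends at 8.0 h |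
| south | 0.059 M | 1.50 equiv |  | one stirred flow tank at steady state, fed with the mixture as stated, mean residence time 8.0 h |
| north-east | 0.059 M | 1.50 equiv (fed, over 6.40 h) | 8.0 h | a stirred flask in which coupling partner is dosed at a steady rate over 6.40 h without added volume, worked up at 8.0 h |
| east | 0.059 M | 1.50 equiv | 8.0 h | a closed flask charged with all of it at once and left for 8.0 h |

- the set-up with the highest amount of product at the outlet or at the end, in percent of the substrate put in ("none" if the first two lie within 2 percentage points) (south-east / south / north-east / east / none)
- amount of product at the outlet or at the end, in percent of the substrate put in, south-east
- amount of product at the outlet or at the end, in percent of the substrate put in, south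
- amount of product at the outlet or at the end, in percent of the substrate put in, north-east
- amount of product at the outlet or at the end, in percent of the substrate put in, east

- the stated concentrations are those of everything mixed, before any reaction; amounts are the same in each set-up
- the feed brings no volume worth counting
- run time (south-east): 8.0 h

Follow one catalyst molecule. Catalyst intermediate B lives 649 s on average and catalyst intermediate C 238 s, whatever the concentrations. At east's charge, catalyst intermediate A waits 288 s for coupling partner. But it falls back 0.338 times per onward step, so free catalyst pays its wait of 283 s for substrate 1.34 times over. Loss to spent catalyst takes 7160 h on average, far longer than the 8.0 h run, so you can ignore it.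

Added up, these give the round time, the time for one turnover at the concentrations of the moment (the inverse of the turnover frequency):

round time at the charge = 1550 s

Each round gives one product per catalyst, so with the round running steadily, yield is about time over round time, times the loading. I take two extreme versions of east. In the first, the concentrations stay at the charge:

8.0 h / 1550 s × 2.9 mol% = 53.7%

In the second, east works throughout at what that yield leaves, 0.0273 M substrate and 0.0568 M coupling partner:

round time = 2270 s, yield = 36.8%

The real east flask starts at the first's concentrations and, while its yield stays below the first's, stays above the second's, so I expect it between them. I take the middle, 45.2%. South works at its outlet concentrations and the dosed flasks begin without one reagent, so I put east first.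

The forecast also put east first, with 46.2%, a little above my middle. It gave south 40.5%, south-east 35.1% and north-east 35.6%, and called the others “limited by catalyst turnover, not by selectivity”.

The simulation gives east first: east 46.1%, south 40.6%, south-east 35.1%, north-east 35.9%.

At the end of east, with 52.1% of the substrate and 68.5% of the coupling partner left, the round time has stretched from 1550 s to 2120 s, and catalyst intermediate B's life is 30.6% of it, with 30.8% of the catalyst standing in that form. A further flask, like south-east but with 0.15 M of substrate, ends with 43.9% of its substrate and 62.9% of its coupling partner, a round time of 1380 s, shorter than at east's charge; that life is 47.0% of it, and 47.3% of its catalyst stands as catalyst intermediate B.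

The numbers are invented; the result is computed.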